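## Retrosynthetic overview

1. Target 34 is disconnected at the C6 ester to eudesm-4(15)-en-6α-ol 28 and O-silyl p-coumaric acid 31. The C8 methylene of 28 is traced back to the C8 ketone 22 (Barton–McCombie deoxygenation).
2. The plan rests on one feature: the exocyclic C4=C15 methylene on ring A sits next to the trans C5–C10 fusion of rings A and B, which carries the quaternary C10 methyl. An alkyne-initiated cation–olefin cyclisation across an E C5=C10 alkene, ended by C9, leaves exactly this pattern.
3. Key disconnection: C4–C5 and C9–C10 of 22 lead back to the open-chain E-enyne enol silane 20. One gold-catalysed operation closes ring A first and ring B directly after.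
4. Compound 20 comes from an Evans syn aldol (sets C6 and C7) between isovaleryl imide 12 and E-enal 9. Enal 9 comes from syn-carbocupration of ethyl but-2-ynoate with a C-silylated pentynylcopper reagent.

Key step: step 11

Remark: eudesmane numbering (C1–C15) is used for all compounds, open-chain ones included; α/β refer to the decalin drawn with the C10 methyl β; the C8 carbinol centre of 23–26 is erased in step 14, so its configuration is of no consequence.

## Route

Step 1
Reactants: 1 (5-chloropent-1-yn-1-yl)trimethylsilane; 2 ethyl but-2-ynoate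
Product: 6 ethyl (2E)-3-methyl-8-(trimethylsilyl)oct-2-en-7-ynoate, via Grignard reagent 3 (not isolated), via alkylcopper reagent 4 (not isolated), via alkenylcopper adduct 5 (not isolated)
Conditions: 1, Mg, cat. I2, THF, reflux; CuBr·SMe2, THF, −40 °C; 2, −78 °C; aq NH4Cl, −78 °C → rt
Reagents that add atoms: none
Why: Syn-carbocupration of an ynoate: the silyl cap removes the acidic alkyne proton that would destroy the organometallic, copper and the new chain add to the same side of the triple bond, and protonation at −78 °C, before the alkenylcopper can equilibrate through its allenolate, keeps the chain trans to the ester (E).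

Step 2
Reactants: 6 ethyl (2E)-3-methyl-8-(trimethylsilyl)oct-2-en-7-ynoate
Product: 7 (2E)-3-methyl-8-(trimethylsilyl)oct-2-en-7-yn-1-ol
Conditions: i-Bu2AlH, CH2Cl2, −78 → 0 °C; aq KNaC4H4O6
Reagents that add atoms: none
Why: 1,2-Reduction of the enoate to the allylic alcohol with i-Bu2AlH, which at low temperature touches neither the trisubstituted alkene nor the silylalkyne.

Step 3
Reactants: 7 (2E)-3-methyl-8-(trimethylsilyl)oct-2-en-7-yn-1-ol
Product: 8 (2E)-3-methyloct-2-en-7-yn-1-ol
Conditions: K2CO3, MeOH, rt
Reagents that add atoms: none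
Why: Base-catalysed protiodesilylation of the alkynyl C–Si bond, placed here because no base-sensitive group is present yet and the free alkyne tolerates every later step up to the gold step.

Step 4
Reactants: 8 (2E)-3-methyloct-2-en-7-yn-1-ol
Product: 9 (2E)-3-methyloct-2-en-7-ynal
Conditions: MnO2, CH2Cl2, rt
Reagents that add atoms: none
Why: Allylic alcohol oxidation with MnO2, which is selective for the allylic position, stops at the aldehyde and should not scramble the E alkene.

Step 5
Reactants: 10 (4S)-4-benzyl-1,3-oxazolidin-2-one; 11 3-methylbutanoyl chloride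
Product: 12 (4S)-4-benzyl-3-(3-methylbutanoyl)-1,3-oxazolidin-2-one
Conditions: Et3N, cat. DMAP, CH2Cl2, 0 °C → rt
Reagents that add atoms: none
Why: N-Acylation of the oxazolidinone by the acid chloride under nucleophilic (DMAP) catalysis, in which the stereocentre of the auxiliary takes no part.

Step 6
Reactants: 12 (4S)-4-benzyl-3-(3-methylbutanoyl)-1,3-oxazolidin-2-one; 9 (2E)-3-methyloct-2-en-7-ynal
Product: 15 (4S)-4-benzyl-3-[(2S,3R,4E)-3-hydroxy-5-methyl-2-(propan-2-yl)dec-4-en-9-ynoyl]-1,3-oxazolidin-2-one, via Z-boron enolate 13 (not isolated), via boron aldolate 14 (not isolated)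
Conditions: Bu2BOTf, Et3N, CH2Cl2, 0 °C; 9, −78 → 0 °C; pH 7 buffer, MeOH, 30% H2O2, 0 °C
Reagents that add atoms: none
Why: Evans boron syn aldol: the Z-boron enolate reacts through a Zimmerman–Traxler chair on the face away from the benzyl group, which sets C7 (S) and C6 (R) in the syn relationship that becomes trans-diequatorial in ring B.

Step 7
Reactants: 15 aldol adduct
Product: 16 (2S,3R,4E)-3-hydroxy-N-methoxy-N,5-dimethyl-2-(propan-2-yl)dec-4-en-9-ynamide
Conditions: MeNH(OMe)·HCl, AlMe3, CH2Cl2, −10 °C → rt; aq KNaC4H4O6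
Reagents that add atoms: N,O-dimethylhydroxylamine hydrochloride, CNOC.Cl
Why: Weinreb transamidation with the aluminium amide, run before silylation because the free C6 hydroxyl group (as its aluminium alkoxide) steers the reagent to the exocyclic carbonyl, and leaving C6 and C7 untouched.

Step 8
Reactants: 16 hydroxy Weinreb amide
Product: 17 (2S,3R,4E)-3-[(tert-butyldimethylsilyl)oxy]-N-methoxy-N,5-dimethyl-2-(propan-2-yl)dec-4-en-9-ynamide
Conditions: TBSOTf, 2,6-lutidine, CH2Cl2, −78 → 0 °C
Reagents that add atoms: tert-butyldimethylsilyl triflate, CC(C)(C)[Si](C)(C)OS(=O)(=O)C(F)(F)F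
Why: Silylation of the hindered allylic alcohol with a silyl triflate and a non-nucleophilic base, conditions too mild to ionise the allylic C6–O bond or to touch the alkyne.

Step 9
Reactants: 17 silyloxy Weinreb amide
Product: 19 (3S,4R,5E)-4-[(tert-butyldimethylsilyl)oxy]-6-methyl-3-(propan-2-yl)undec-5-en-10-yn-2-one, via dilithiated hemiaminal 18 (not isolated)
Conditions: MeLi (3 equiv), THF, −78 → −20 °C; aq NH4Cl
Reagents that add atoms: methyllithium, [Li]C
Why: Weinreb ketone synthesis: the first equivalent of MeLi only deprotonates the alkyne (restored on work-up), the chelated tetrahedral adduct 18 blocks a second addition, and the low temperature protects the C7 stereocentre and the β-silyloxy group.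

Step 10
Reactants: 19 methyl ketone
Product: 20 (3S,4R,5E)-2,4-bis[(tert-butyldimethylsilyl)oxy]-6-methyl-3-(propan-2-yl)undeca-1,5-dien-10-yne
Conditions: TBSOTf, Et3N, CH2Cl2, −78 → 0 °C; aq NaHCO3; Et3N-deactivated silica
Reagents that add atoms: tert-butyldimethylsilyl triflate, CC(C)(C)[Si](C)(C)OS(=O)(=O)C(F)(F)F
Why: Soft enolisation (silyl triflate plus amine): the O-silylated ketone loses a proton from the open C9 methyl group rather than from the congested C7–H, whose removal would build a badly strained tetrasubstituted enol silane, and no strong base is present that would metallate and C-silylate the terminal alkyne.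

Step 11
Reactants: 20 open-chain E-enyne enol silane
Product: 22 6α-[(tert-butyldimethylsilyl)oxy]eudesm-4(15)-en-8-one (5S,6R,7S,10R), via alkenylgold ketone 21 (not isolated)
Conditions: Ph3PAuCl (5 mol %), AgSbF6 (5 mol %), i-PrOH (2 equiv), CH2Cl2 (0.02 M), −20 °C → rt
Reagents that add atoms: none
Why: Proposed new method: Ph3PAu+ binds the terminal C4≡C15 alkyne, C5 of the alkene attacks C4 anti to gold while charge builds on tertiary C10 (the open form of a cyclopropyl gold carbene), C9 of the enol silane bonds to C10 on the opposite alkene face, i-PrOH takes the silyl group from the C8 silyloxycarbenium ion, and the proton so released cleaves the C15–Au bond of 21 to leave the methylene and return the catalyst. The closest known reaction types are the alkyne-initiated 6-exo-dig polycyclisation of E-1,6-enynes under cationic monovalent gold ended by oxygen, nitrogen or arene nucleophiles, the gold-catalysed addition of silyl enol ethers to alkynes in the presence of an alcohol, and Lewis-acid cation–olefin cascades ended by silyl enol ethers; joining the first of these to an enol silane terminator is the untested part. Ring A closes 6-exo-dig at the alkyne (endo with respect to the alkene) and ring B closes 6-endo-trig at the enol silane. C5 and C10 are set relative to each other by stereospecific anti addition across the E alkene in a chair–chair array, which puts H5 and the C10 methyl trans-diaxial and so gives the trans fusion. They are set relative to C6 and C7 by the choice of alkene face: only one face lets the C6 silyloxy and C7 isopropyl groups lie equatorial and turns H6, not oxygen, towards the C10 methyl (allylic 1,3-strain). The step needs six- rather than five-membered first closure, secured by the methyl group on C10 and the electron-withdrawing C6 oxygen that both keep charge off C5, and carbon rather than alcohol capture at C10, secured by the intramolecular six-membered closure and by a hindered alcohol used in small excess at high dilution.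

Step 12
Reactants: 22 6α-silyloxyeudesm-4(15)-en-8-one
Product: 23 6α-[(tert-butyldimethylsilyl)oxy]eudesm-4(15)-en-8β-ol
Conditions: LiBH(s-Bu)3, THF, −78 °C; NaOH, H2O2, 0 °C
Reagents that add atoms: none
Why: Ketone reduction by a bulky trialkylborohydride: the axial path to C8 is closed by the syn-axial C10 methyl, so hydride should arrive equatorially and give the axial 8β-alcohol, while the non-basic conditions leave C7 and the β-silyloxy group at C6 alone.

Step 13
Reactants: 23 8β-alcohol
Product: 26 O-[6α-(tert-butyldimethylsilyloxy)eudesm-4(15)-en-8β-yl] S-methyl dithiocarbonate, via sodium alkoxide 24 (not isolated), via sodium xanthate 25 (not isolated)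
Conditions: NaH, cat. imidazole, THF, 0 → 40 °C; CS2; MeI, rt
Reagents that add atoms: carbon disulfide, S=C=S; iodomethane, CI
Why: Xanthate formation (first stage of the Barton–McCombie deoxygenation): the small, linear CS2 is accepted even by a crowded alkoxide, S-methylation fixes the adduct, and the silyl ether and alkene are inert to NaH.

Step 14
Reactants: 26 S-methyl xanthate
Product: 27 6α-[(tert-butyldimethylsilyl)oxy]eudesm-4(15)-ene (5S,6S,7S,10R)
Conditions: Bu3SnH, AIBN, toluene, 90 °C
Reagents that add atoms: none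
Why: Barton–McCombie deoxygenation: the stannyl radical adds to C=S, the secondary C8 radical released by fragmentation abstracts hydrogen from Bu3SnH, no leaving group sits β to C8, and the distant C4=C15 alkene cannot be reached within the rigid trans-decalin.

Step 15
Reactants: 27 6α-silyloxyeudesm-4(15)-ene
Product: 28 (5S,6S,7S,10R)-eudesm-4(15)-en-6-ol (6α-OH)
Conditions: Bu4NF, THF, 55 °C
Reagents that add atoms: none
Why: Fluoride-induced cleavage of the hindered secondary silyl ether, driven by Si–F bond formation and helped by gentle heating, under which the alkene and all four stereocentres are stable.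

Step 16
Reactants: 29 p-coumaric acid
Product: 31 (2E)-3-{4-[(tert-butyldimethylsilyl)oxy]phenyl}prop-2-enoic acid, via bis-silyl derivative 30 (not isolated)
Conditions: TBSCl, imidazole, DMF, rt; then AcOH/THF/H2O, rt
Reagents that add atoms: tert-butyldimethylsilyl chloride, CC(C)(C)[Si](C)(C)Cl
Why: Exhaustive silylation followed by selective hydrolysis of the far more labile silyl ester, which leaves the aryl silyl ether in place and frees the acid for coupling.

Step 17
Reactants: 28 eudesm-4(15)-en-6α-ol; 31 O-silyl p-coumaric acid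
Product: 33 eudesm-4(15)-en-6α-yl (2E)-3-{4-[(tert-butyldimethylsilyl)oxy]phenyl}prop-2-enoate, via mixed anhydride 32 (not isolated)
Conditions: 31, 2,4,6-Cl3C6H2COCl, Et3N, toluene, rt; 28, DMAP, toluene, 40 °C
Reagents that add atoms: none
Why: Yamaguchi esterification: DMAP attacks the mixed anhydride 32 at the cinnamoyl carbonyl and the resulting acylpyridinium ion acylates the hindered equatorial C6 alcohol with retention at C6, the phenol being masked against self-acylation.

Step 18
Reactants: 33 silyl-protected ester
Product: 34 target, (5S,6S,7S,10R)-eudesm-4(15)-en-6-yl (2E)-3-(4-hydroxyphenyl)prop-2-enoate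
Conditions: Bu4NF, AcOH, THF, 0 °C
Reagents that add atoms: none
Why: Buffered fluoride cleavage of the aryl silyl ether, which is much faster than any attack on the hindered cinnamate ester and leaves the E alkene and the exocyclic methylene untouched.

## Compound list

1 | (5-chloropent-1-yn-1-yl)trimethylsilane | C[Si](C)(C)C#CCCCCl | starting material
2 | ethyl but-2-ynoate | CC#CC(=O)OCC | starting material
3 | [5-(trimethylsilyl)pent-4-yn-1-yl]magnesium chloride | C[Si](C)(C)C#CCCC[Mg]Cl | intermediate
4 | [5-(trimethylsilyl)pent-4-yn-1-yl]copper | C[Si](C)(C)C#CCCC[Cu] | intermediate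
5 | alkenylcopper adduct (Cu cis to the new chain) | CCOC(=O)/C([Cu])=C(\C)CCCC#C[Si](C)(C)C | intermediate
6 | ethyl (2E)-3-methyl-8-(trimethylsilyl)oct-2-en-7-ynoate | CCOC(=O)/C=C(\C)CCCC#C[Si](C)(C)C | intermediate
7 | (2E)-3-methyl-8-(trimethylsilyl)oct-2-en-7-yn-1-ol | OC/C=C(\C)CCCC#C[Si](C)(C)C | intermediate
8 | (2E)-3-methyloct-2-en-7-yn-1-ol | OC/C=C(\C)CCCC#C | intermediate
9 | (2E)-3-methyloct-2-en-7-ynal | O=C/C=C(\C)CCCC#C | intermediate
10 | (4S)-4-benzyl-1,3-oxazolidin-2-one | O=C1N[C@@H](Cc2ccccc2)CO1 | starting material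
11 | 3-methylbutanoyl chloride (isovaleryl chloride) | CC(C)CC(=O)Cl | starting material
12 | (4S)-4-benzyl-3-(3-methylbutanoyl)-1,3-oxazolidin-2-one | CC(C)CC(=O)N1[C@@H](Cc2ccccc2)COC1=O | intermediate
13 | dibutylboron Z-enolate of 12 | CC(C)/C=C(\OB(CCCC)CCCC)N1[C@@H](Cc2ccccc2)COC1=O | intermediate
14 | dibutylboron aldolate | C#CCCC/C(C)=C/[C@@H](OB(CCCC)CCCC)[C@H](C(C)C)C(=O)N1[C@@H](Cc2ccccc2)COC1=O | intermediate
15 | (4S)-4-benzyl-3-[(2S,3R,4E)-3-hydroxy-5-methyl-2-(propan-2-yl)dec-4-en-9-ynoyl]-1,3-oxazolidin-2-one | C#CCCC/C(C)=C/[C@@H](O)[C@H](C(C)C)C(=O)N1[C@@H](Cc2ccccc2)COC1=O | intermediate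
16 | (2S,3R,4E)-3-hydroxy-N-methoxy-N,5-dimethyl-2-(propan-2-yl)dec-4-en-9-ynamide | C#CCCC/C(C)=C/[C@@H](O)[C@H](C(C)C)C(=O)N(C)OC | intermediate
17 | (2S,3R,4E)-3-[(tert-butyldimethylsilyl)oxy]-N-methoxy-N,5-dimethyl-2-(propan-2-yl)dec-4-en-9-ynamide | C#CCCC/C(C)=C/[C@@H](O[Si](C)(C)C(C)(C)C)[C@H](C(C)C)C(=O)N(C)OC | intermediate
18 | dilithiated tetrahedral adduct (lithium acetylide, lithium hemiaminal; hemiaminal carbon not defined) | [Li]C#CCCC/C(C)=C/[C@@H](O[Si](C)(C)C(C)(C)C)[C@H](C(C)C)C(C)(O[Li])N(C)OC | intermediate
19 | (3S,4R,5E)-4-[(tert-butyldimethylsilyl)oxy]-6-methyl-3-(propan-2-yl)undec-5-en-10-yn-2-one | C#CCCC/C(C)=C/[C@@H](O[Si](C)(C)C(C)(C)C)[C@H](C(C)C)C(C)=O | intermediate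
20 | (3S,4R,5E)-2,4-bis[(tert-butyldimethylsilyl)oxy]-6-methyl-3-(propan-2-yl)undeca-1,5-dien-10-yne | C#CCCC/C(C)=C/[C@@H](O[Si](C)(C)C(C)(C)C)[C@H](C(C)C)C(=C)O[Si](C)(C)C(C)(C)C | intermediate
21 | (triphenylphosphine)gold C15-alkenyl derivative of 22 (Au trans to C5) | [Au-]([P+](c1ccccc1)(c1ccccc1)c1ccccc1)/C=C1\CCC[C@]2(C)CC(=O)[C@@H](C(C)C)[C@H](O[Si](C)(C)C(C)(C)C)[C@@H]12 | intermediate
22 | 6α-[(tert-butyldimethylsilyl)oxy]eudesm-4(15)-en-8-one (5αH, 7αH, 10β-Me) | C=C1CCC[C@]2(C)CC(=O)[C@@H](C(C)C)[C@H](O[Si](C)(C)C(C)(C)C)[C@@H]12 | intermediate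
23 | 6α-[(tert-butyldimethylsilyl)oxy]eudesm-4(15)-en-8β-ol | C=C1CCC[C@]2(C)C[C@@H](O)[C@@H](C(C)C)[C@H](O[Si](C)(C)C(C)(C)C)[C@@H]12 | intermediate
24 | sodium 8β-alkoxide of 23 | C=C1CCC[C@]2(C)C[C@@H]([O-])[C@@H](C(C)C)[C@H](O[Si](C)(C)C(C)(C)C)[C@@H]12.[Na+] | intermediate
25 | sodium 8β-xanthate | C=C1CCC[C@]2(C)C[C@@H](OC(=S)[S-])[C@@H](C(C)C)[C@H](O[Si](C)(C)C(C)(C)C)[C@@H]12.[Na+] | intermediate
26 | O-[6α-(tert-butyldimethylsilyloxy)eudesm-4(15)-en-8β-yl] S-methyl dithiocarbonate | C=C1CCC[C@]2(C)C[C@@H](OC(=S)SC)[C@@H](C(C)C)[C@H](O[Si](C)(C)C(C)(C)C)[C@@H]12 | intermediate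
27 | 6α-[(tert-butyldimethylsilyl)oxy]eudesm-4(15)-ene | C=C1CCC[C@]2(C)CC[C@@H](C(C)C)[C@H](O[Si](C)(C)C(C)(C)C)[C@@H]12 | intermediate
28 | (5S,6S,7S,10R)-eudesm-4(15)-en-6-ol | C=C1CCC[C@]2(C)CC[C@@H](C(C)C)[C@H](O)[C@@H]12 | intermediate
29 | p-coumaric acid | O=C(O)/C=C/c1ccc(O)cc1 | starting material
30 | tert-butyldimethylsilyl (2E)-3-{4-[(tert-butyldimethylsilyl)oxy]phenyl}prop-2-enoate | CC(C)(C)[Si](C)(C)OC(=O)/C=C/c1ccc(O[Si](C)(C)C(C)(C)C)cc1 | intermediate
31 | (2E)-3-{4-[(tert-butyldimethylsilyl)oxy]phenyl}prop-2-enoic acid | O=C(O)/C=C/c1ccc(O[Si](C)(C)C(C)(C)C)cc1 | intermediate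
32 | mixed anhydride of 31 and 2,4,6-trichlorobenzoic acid | O=C(/C=C/c1ccc(O[Si](C)(C)C(C)(C)C)cc1)OC(=O)c1c(Cl)cc(Cl)cc1Cl | intermediate
33 | eudesm-4(15)-en-6α-yl (2E)-3-{4-[(tert-butyldimethylsilyl)oxy]phenyl}prop-2-enoate | C=C1CCC[C@]2(C)CC[C@@H](C(C)C)[C@H](OC(=O)/C=C/c3ccc(O[Si](C)(C)C(C)(C)C)cc3)[C@@H]12 | intermediate
34 | (5S,6S,7S,10R)-eudesm-4(15)-en-6-yl (2E)-3-(4-hydroxyphenyl)prop-2-enoate | C=C1CCC[C@]2(C)CC[C@@H](C(C)C)[C@H](OC(=O)/C=C/c3ccc(O)cc3)[C@@H]12 | target

## Step count and risks

Total number of steps: 18. Longest linear sequence: 16 steps (1–4, 6–15, 17, 18).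

**Step 11.**
- What may go wrong: acid traces from the catalyst system may protodesilylate the enol silane before the alkyne is engaged. The alcohol may capture the developing C10 cation in place of C9. The allylic C6–O bond may ionise. The first closure may be five-membered.
- The fallback sets out from 17 and comes back at 22, using documented reaction classes only.
- The terminator is changed from an enol silane to a β-keto ester. This is the class of carbon nucleophile whose capture of gold-activated 1,6-enynes is established. It also brings its own proton for protodeauration, so neither a silyl transfer nor an added alcohol is needed.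
- Crossed Claisen acylation of the lithium enolate of allyl acetate (LiN(i-Pr)2, THF, −78 °C, in excess to cover the alkyne proton) by Weinreb amide 17 should give the open-chain allyl β-keto ester F1.
- Ph3PAuCl/AgSbF6 in CH2Cl2 without alcohol should then close both rings through the same chair–chair array and give the bicyclic allyl β-keto ester F2. Its C9 centre is enolisable and is removed in the next operation.
- Deallylative decarboxylation with zerovalent palladium (Pd(PPh3)4, morpholine, THF, rt; Tsuji-type) delivers ketone 22.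

**Step 7.**
- What may go wrong: the aluminium amide may attack the ring carbonyl of the auxiliary (endocyclic cleavage), or retro-aldol cleavage may occur, because the isopropyl group shields the acyl carbon.
- The fallback sets out from 15 and comes back at 19, so that steps 7–9 are bypassed.
- Silylation is done first (TBSOTf, 2,6-lutidine, CH2Cl2) and gives the silyl ether imide F3.
- The small, soft thiolate LiSEt (EtSH, n-BuLi, THF, 0 °C) displaces the auxiliary at the exocyclic carbonyl and gives the S-ethyl thioester F4.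
- Me2CuLi (excess, Et2O, −78 → −30 °C) converts the thioester into methyl ketone 19 without a second addition.

**Step 13.**
- What may go wrong: thiocarbonylation of the axial C8 alkoxide may be sluggish, because the syn-axial C10 methyl and the C7 isopropyl group crowd it. The xanthate may also undergo thermal syn elimination during step 14.
- The fallback sets out from 22 and comes back at 27. It replaces the alcohol and radical sequence (steps 12–14) by a polar deoxygenation of the ketone itself.
- Condensation with TsNHNH2 (EtOH, 60 °C) gives the C8 tosylhydrazone F5.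
- Reduction with catecholborane (CHCl3, 0 °C), then NaOAc·3H2O at reflux, expels sulfinate and dinitrogen from the intermediate diazene and leaves the C8 methylene of 27. At this temperature the uncatalysed borane does not add to the C4=C15 alkene.

## Further compounds

F1 | step 11 | prop-2-en-1-yl (4S,5R,6E)-5-[(tert-butyldimethylsilyl)oxy]-7-methyl-3-oxo-4-(propan-2-yl)dodec-6-en-11-ynoate | C#CCCC/C(C)=C/[C@@H](O[Si](C)(C)C(C)(C)C)[C@H](C(C)C)C(=O)CC(=O)OCC=C
F2 | step 11 | prop-2-en-1-yl 6α-[(tert-butyldimethylsilyl)oxy]-8-oxoeudesm-4(15)-ene-9β-carboxylate | C=C1CCC[C@]2(C)[C@@H](C(=O)OCC=C)C(=O)[C@@H](C(C)C)[C@H](O[Si](C)(C)C(C)(C)C)[C@@H]12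
F3 | step 7 | (4S)-4-benzyl-3-[(2S,3R,4E)-3-[(tert-butyldimethylsilyl)oxy]-5-methyl-2-(propan-2-yl)dec-4-en-9-ynoyl]-1,3-oxazolidin-2-one | C#CCCC/C(C)=C/[C@@H](O[Si](C)(C)C(C)(C)C)[C@H](C(C)C)C(=O)N1[C@@H](Cc2ccccc2)COC1=O
F4 | step 7 | S-ethyl (2S,3R,4E)-3-[(tert-butyldimethylsilyl)oxy]-5-methyl-2-(propan-2-yl)dec-4-en-9-ynethioate | C#CCCC/C(C)=C/[C@@H](O[Si](C)(C)C(C)(C)C)[C@H](C(C)C)C(=O)SCC
F5 | step 13 | 6α-[(tert-butyldimethylsilyl)oxy]eudesm-4(15)-en-8-one 4-methylbenzenesulfonylhydrazone (NHTs syn to C9) | C=C1CCC[C@]2(C)C/C(=N\NS(=O)(=O)c3ccc(C)cc3)[C@@H](C(C)C)[C@H](O[Si](C)(C)C(C)(C)C)[C@@H]12
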